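## The problem

The target joins two chromans through a central benzene ring D (locants: chroman 1 = O1, C2, C3, C4 with benzo ring A; ring E on C3 through E1; ring D on C4 through D1, with OMe on D2, OH on D4 and chroman 2 on D6; chroman 2 = O1'', C2'', C3'', C4'' with benzo ring F). Chroman 1 is a 3,4-diarylchroman and chroman 2 a 3-arylchroman; because D6 is next to D1, C4 sits between the D2 methoxy group and chroman 2 and is a crowded, doubly benzylic carbon at which every bond formation is slow. Of the three stereocentres, C3 (R) and C4 (S) are neighbours and trans, so one can set the other, whereas C3'' (R) lies five bonds from C4 behind ring D and can neither steer nor be steered; the relation of the C3/C4 pair to C3'' must come from a reagent. Rings A, D and F are resorcinol-type rings of nearly equal electron density, and ring D must end with a methyl ether at D2 but a free hydroxyl at D4, so neither a late electrophilic substitution at D1 nor a late dealkylation can be trusted to pick the right site. The four phenols and the C4–H bond make the final compound sensitive to oxidants and strong acid, so the phenols must travel as ethers that leave under neutral conditions, and nothing that cleaves aryl methyl ethers may be used once ring E and the D2 methoxy group are present. The feature that opens the route is that O1–C8a–C4a–C4 is a latent ortho-quinone methide, stabilised at C4 by the 7-oxygen of ring A (para to C4a) and by donor ring D, while C2–C3 is a latent enol ether with ring E on its nucleophilic β-carbon; the pyran ring of chroman 1 can thus be closed by an oxa-[4+2] cycloaddition that forms C3–C4 and O1–C2 and sets C3 and C4 together.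

## Retrosynthesis

**35 ⇐ 34 ⇐ 32.** The four phenols are uncovered last by cutting the four O–benzyl bonds of 34. Benzyl is the only phenol protecting group of the late stages because it survives bases, hydrides, organolithiums and mild acid and leaves under neutral hydrogenolysis, which touches neither methyl ethers nor stereocentres. 34 is traced to the 2-ethoxy compound 32 by exchanging C2–H for C2–O: the acetal carbon is what remains of an enol ether, and its ionic reduction removes a temporary stereocentre. This costs one step but lets the 2π partner of the key step be an electron-rich enol ether.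

**32 ⇐ 30 + 5 (key disconnection).** Cutting C3–C4 and O1–C2 of 32 in a retro-[4+2] gives the ortho-quinone methide 31 and the (E)-enol ether 5; 31 cannot be stored and is reached in the flask from the ortho-hydroxybenzhydrol 30. The neighbouring cuts are weaker. A cut at C4–D1 would mean arylating a chroman cation, with no control at C4 and no site control on ring D. A cut at C3–E1 would mean an arylation at the most crowded position. The chosen cut forms both bonds that flank the two new stereocentres in one operation from planar precursors, so relative configuration follows from alkene geometry and mode of approach, and absolute configuration from one chiral catalyst. The diarylchroman with two stereocentres is reduced to a benzhydrol whose carbinol configuration does not matter and an achiral enol ether. The forward reaction must form 31 under acid mild enough for benzyl ethers and enol ether, add 5 endo with its β-carbon to C4, and choose one face of 31 without help from the remote C3'' centre.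

**5 ⇐ 3 + 4 ⇐ 2 ⇐ 1.** The aryl–vinyl bond of 5 is cut to aryl bromide 3 and the commercial (E)-boronate 4. The alkoxy group is lost when 32 is reduced, so ethoxy serves as well as methoxy and comes with fixed alkene geometry. An alkoxymethylene Wittig reaction on the corresponding aldehyde would give both alkene isomers and with them both C3 epimers. 3 comes from 2 by bromination para to a methoxy group, and 2 from 2,6-dimethoxyphenol (1) by benzylation.

**30 ⇐ 28 + 9.** The C4–C4a bond is cut to aldehyde 28 and the dilithio derivative 29 of bromophenol 9. The opposite polarity (a D1 organometallic and a ring A aldehyde) would need a halogen at D1 of chroman 2, and halogenation there cannot tell D1 from D5 or from C6'' of ring F. With the phenoxide as its own protecting group, no deprotection has to be run on the acid-labile benzhydrol. 9 goes back to 3-(benzyloxy)phenol (6) through acetate 7 and bromide 8; the acetate only serves to make the benzyloxy group the sole director of the bromination.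

**28 ⇐ 27 ⇐ 26 ⇐ 24.** The formyl carbon of 28 is the future C4, and it is also what tells D2 from D4. Removing the methyl group gives 27 and removing the D4 benzyl group gives 26, in which the D2 hydroxyl is hydrogen-bonded to the formyl group and the D4 hydroxyl is not. The forward order (weak-base benzylation, then methylation) is therefore regiochemically fixed. Cutting the D1–CHO bond of 26 leads to the free resorcinol 24, in which D1 and D5 are equivalent and ring D is far more nucleophilic than the ring F diether. The forward formylation must go next to the chroman substituent and not between the two hydroxyls, the usual course for 5-alkylresorcinols. This sequence replaces both a D1 bromination and a ring D building block with pre-differentiated oxygens, for which no selective entry exists.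

**24 ⇐ 23 ⇐ 22 ⇐ 21 ⇐ 19 + 13.** 24 comes from the bis(methoxymethyl) ether 23. Acetals are needed on ring D because free phenols would not survive the enolate chemistry and methyl ethers could not be removed later beside a benzyl ether. Chroman 2 is opened at O1''–C8a'' to bromo alcohol 22 (forward: palladium-catalysed intramolecular etherification), the primary alcohol is traced to imide 21, and the C3''–C4'' bond is cut to arylacetyl oxazolidinone 19 and benzylic bromide 13. Asymmetric hydrogenation of an isoflavene or an α-arylcinnamic acid would be shorter, but the auxiliary alkylation is preferred because its sense is predictable: the (R)-auxiliary gives (R) at C3''. Alkylation and hydride cleavage must both spare the acidic α-aryl centre.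

**Small pieces.** 19 comes from acid 16 and (R)-4-benzyloxazolidin-2-one (17); 16 from methyl 3,5-dihydroxyphenylacetate (14) through 15; 13 from 2-bromo-4-hydroxybenzaldehyde (10) through 11 and 12. All are one-step functional group changes.

## Roads not taken

Alternative 1: The cut goes through both ring D–carbon bonds at once, D6–C3'' and D1–C4. Forward, fluoride converts the silylaryl triflate A1 into its aryne, which inserts into the C(O)–CH bond of β-keto ester A2 (aryne acyl-alkylation) to give the ortho-aroyl arylacetic ester A3.
- Merits: the methoxy group of the aryne sends the carbon nucleophile to the distal aryne carbon, so the arylacetic carbon lands on D6 and the aroyl group on D1 beside the methoxy group. That is the pattern for which the chosen plan needs steps 17 to 19. Ring A, C4, C3'' and ring F are brought together in one operation.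
- Weak points: no ring closes and no stereocentre is set. A3 is racemic at an acidic carbon, so C3'' needs a resolution or a later correction. The diaryl ketone, flanked by two ortho substituents, must still be turned into C4 with ring E, C3 and C2 attached, so the whole stereochemical problem of chroman 1 remains, now on a hindered benzophenone. A1 is itself several steps from a differentiated resorcinol.
- Comparison: this road fixes the substitution pattern of ring D better than the chosen one, and that is conceded. Against it, the chosen plan sets C3'' with a predictable auxiliary and creates C3, C4 and the pyran ring in its key step.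

Alternative 2: The cut is D6–C3'' together with C4''–C4a'', so chroman 2 is assembled last on a finished chroman 1. Bromine–lithium exchange on A4 and addition to vinylboronate A5 give a boron ate complex; Pd(OAc)2 with a chiral ferrocenyl bisphosphine and aryl triflate A6 then trigger a 1,2-metallate shift (conjunctive coupling) to the secondary boronic ester A7, with C3'' set by the catalyst.
- Merits: three components meet in one step, and C3'' is set catalytically and late. In this respect it is better than a stoichiometric auxiliary and more convergent.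
- Weak points: A4 is the hard part of the molecule (chroman 1 with both stereocentres and a bromine next to the crowded C4), and this strategy does not say how to make it. The migrating aryl group carries a bulky ortho substituent, which slows the metallate shift. The catalyst must work beside two existing stereocentres (matched and mismatched pairing). A7 still needs one-carbon homologation at boron, oxidation, acetal removal and ring closure before chroman 2 exists.
- Comparison: the chosen plan places its key step on chroman 1, the harder problem, and settles C3'' early on simple material at the price of an auxiliary.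

Alternative 3: The cut removes three bonds of ring D (D1–D2, D2–D3, D4–D5), so ring D is made last. Irradiation of diazo enone A8 induces a Wolff rearrangement to a vinylketene, which adds the siloxyalkyne A9 in a [2+2] cycloaddition; four-electron ring opening and six-electron ring closure then give phenol A10 (Danheiser benzannulation).
- Merits: the D2 hydroxyl and the D4 silyl ether are born differentiated, so methylation and desilylation finish ring D with full regiocontrol and without electrophilic substitution on a crowded ring. Here it is better than the chosen plan.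
- Weak points: A8 must carry both chromans and all three stereocentres. C4 becomes an allylic, γ-enone carbon that can epimerise through dienol or ketene intermediates. Building the trisubstituted enone between two secondary carbons and the diazo transfer add many steps. Photolysis of a substrate with four benzyl aryl ethers is unlikely to be clean, and the electrocyclisation must make a ring bond at the most hindered carbon, D1.
- Comparison: the benzannulation settles ring D more elegantly, but only after the chromans and their stereocentres have been made by other means. The chosen plan spends three ordinary steps on ring D and uses its one demanding step to make chroman 1 with C3 and C4.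

Key step: step 21

Assumption (remark on the chemistry): the sense of induction of a BINOL-derived phosphoric acid on this hindered methide cannot be predicted safely. Step 21 is run with whichever enantiomer of 3,3'-bis(2,4,6-triisopropylphenyl)-1,1'-binaphthyl-2,2'-diyl hydrogen phosphate, TRIP, furnishes the (3R,4S) product.

## Steps

Step 1
Reactants: 1 2,6-dimethoxyphenol
Product: 2 2-(benzyloxy)-1,3-dimethoxybenzene
Conditions: BnBr, K2CO3, DMF, 60 °C
Reagents that add atoms: benzyl bromide, BrCc1ccccc1
Why: Williamson ether synthesis (SN2 of the phenoxide on a benzylic bromide); the flanked phenol is still readily alkylated in DMF.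

Step 2
Reactants: 2 2-(benzyloxy)-1,3-dimethoxybenzene
Product: 3 2-(benzyloxy)-4-bromo-1,3-dimethoxybenzene
Conditions: NBS, MeCN, 0 °C → rt
Reagents that add atoms: N-bromosuccinimide, O=C1CCC(=O)N1Br
Why: Electrophilic aromatic bromination; the central benzyloxy group is twisted out of conjugation by its two neighbours, so the ring should react para to one methoxy group and ortho to the other, as 1,2,3-trialkoxybenzenes do, and one equivalent of NBS should stop at the monobromide.

Step 3
Reactants: 3 2-(benzyloxy)-4-bromo-1,3-dimethoxybenzene; 4 (E)-2-(2-ethoxyethenyl)-4,4,5,5-tetramethyl-1,3,2-dioxaborolane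
Product: 5 2-(benzyloxy)-4-[(E)-2-ethoxyethenyl]-1,3-dimethoxybenzene
Conditions: Pd(OAc)2 (2 mol %), SPhos (4 mol %), K3PO4, 1,4-dioxane/H2O, 80 °C
Reagents that add atoms: none
Why: Suzuki–Miyaura coupling, which transfers the vinyl group with retention of alkene geometry, so 5 should be obtained as the (E)-enol ether only; the basic medium leaves the enol ether intact and the electron-rich biaryl phosphine copes with the ortho-substituted bromide.

Step 4
Reactants: 6 3-(benzyloxy)phenol
Product: 7 3-(benzyloxy)phenyl acetate
Conditions: Ac2O, pyridine, rt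
Reagents that add atoms: acetic anhydride, CC(=O)OC(C)=O
Why: O-acylation of the phenol; the acetate turns the hydroxyl into a weak donor so that the benzyloxy group alone directs the next step.

Step 5
Reactants: 7 3-(benzyloxy)phenyl acetate
Product: 8 5-(benzyloxy)-2-bromophenyl acetate
Conditions: NBS, MeCN, rt
Reagents that add atoms: N-bromosuccinimide, O=C1CCC(=O)N1Br
Why: Electrophilic bromination para to the benzyloxy group, the usual site for an alkoxyarene that also carries a less donating acyloxy group; this places bromine ortho to the masked hydroxyl.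

Step 6
Reactants: 8 5-(benzyloxy)-2-bromophenyl acetate
Product: 9 5-(benzyloxy)-2-bromophenol
Conditions: K2CO3 (cat.), MeOH, rt
Reagents that add atoms: none
Why: Base-catalysed transesterification (methanolysis) of the aryl acetate; aryl bromide and benzyl ether are inert.

Step 7
Reactants: 10 2-bromo-4-hydroxybenzaldehyde
Product: 11 4-(benzyloxy)-2-bromobenzaldehyde
Conditions: BnBr, K2CO3, DMF, rt
Reagents that add atoms: benzyl bromide, BrCc1ccccc1
Why: Williamson ether synthesis; the hydroxyl para to the formyl group is acidic and is alkylated cleanly.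

Step 8
Reactants: 11 4-(benzyloxy)-2-bromobenzaldehyde
Product: 12 [4-(benzyloxy)-2-bromophenyl]methanol
Conditions: NaBH4, MeOH/THF, 0 °C
Reagents that add atoms: none
Why: Borohydride reduction of the aldehyde; aryl bromide and benzyl ether are untouched.

Step 9
Reactants: 12 [4-(benzyloxy)-2-bromophenyl]methanol
Product: 13 4-(benzyloxy)-2-bromo-1-(bromomethyl)benzene
Conditions: PBr3, CH2Cl2, 0 °C
Reagents that add atoms: phosphorus tribromide, BrP(Br)Br
Why: Conversion of the benzylic alcohol into the bromide by PBr3 (SN2 displacement of the activated hydroxyl); the ortho bromine atom makes this benzylic bromide less prone to ionise than a 2-alkoxy analogue, so it should be stable enough to handle.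

Step 10
Reactants: 14 methyl (3,5-dihydroxyphenyl)acetate
Product: 15 methyl [3,5-bis(methoxymethoxy)phenyl]acetate
Conditions: MOMCl, iPr2NEt, CH2Cl2, 0 °C → rt
Reagents that add atoms: chloromethyl methyl ether, COCCl
Why: O-alkylation of both phenols to methoxymethyl acetals, chosen because they tolerate enolates, hydride and palladium catalysis and are later removed by mild acid beside a benzyl ether.

Step 11
Reactants: 15 methyl [3,5-bis(methoxymethoxy)phenyl]acetate
Product: 16 [3,5-bis(methoxymethoxy)phenyl]acetic acid
Conditions: LiOH·H2O, THF/MeOH/H2O, rt; then cold dilute HCl to pH 4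
Reagents that add atoms: lithium hydroxide, [Li+].[OH-]
Why: Saponification of the methyl ester; the acetals are stable to base and to the brief cold acidification.

Step 12
Reactants: 16 [3,5-bis(methoxymethoxy)phenyl]acetic acid; 17 (R)-4-benzyloxazolidin-2-one
Product: 19 (4R)-4-benzyl-3-{[3,5-bis(methoxymethoxy)phenyl]acetyl}-1,3-oxazolidin-2-one, via mixed pivalic anhydride 18 (not isolated)
Conditions: PivCl, Et3N, THF, −20 °C; then 17, LiCl, −20 °C → rt
Reagents that add atoms: none
Why: N-acylation of the oxazolidinone through the mixed pivalic anhydride (LiCl/Et3N protocol); the nucleophile attacks the unhindered arylacetyl carbonyl and not the pivaloyl carbonyl.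

Step 13
Reactants: 19 (4R)-4-benzyl-3-{[3,5-bis(methoxymethoxy)phenyl]acetyl}-1,3-oxazolidin-2-one; 13 4-(benzyloxy)-2-bromo-1-(bromomethyl)benzene
Product: 21 (4R)-4-benzyl-3-{(2R)-3-[4-(benzyloxy)-2-bromophenyl]-2-[3,5-bis(methoxymethoxy)phenyl]propanoyl}-1,3-oxazolidin-2-one, via sodium enolate 20 (not isolated)
Conditions: NaN(SiMe3)2, THF, −78 °C; then 13, −78 → −30 °C
Reagents that add atoms: none
Why: Evans asymmetric alkylation: the chelated sodium (Z)-enolate 20 is attacked by the benzylic bromide on the face opposite the benzyl group of the (R)-auxiliary, which should give the (R) configuration at the new centre (the future C3''); low temperature and the non-nucleophilic base protect the acidic α-aryl centre from epimerisation.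

Step 14
Reactants: 21 (4R)-4-benzyl-3-{(2R)-3-[4-(benzyloxy)-2-bromophenyl]-2-[3,5-bis(methoxymethoxy)phenyl]propanoyl}-1,3-oxazolidin-2-one
Product: 22 (2R)-3-[4-(benzyloxy)-2-bromophenyl]-2-[3,5-bis(methoxymethoxy)phenyl]propan-1-ol
Conditions: LiBH4, MeOH (1 equiv), Et2O/THF, 0 °C
Reagents that add atoms: none
Why: Reductive cleavage of the N-acyl oxazolidinone with LiBH4 at the exocyclic carbonyl; the mild hydride should not epimerise the α-aryl centre, aryl bromide and acetals survive, and the auxiliary is recovered.

Step 15
Reactants: 22 (2R)-3-[4-(benzyloxy)-2-bromophenyl]-2-[3,5-bis(methoxymethoxy)phenyl]propan-1-ol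
Product: 23 (3R)-7-(benzyloxy)-3-[3,5-bis(methoxymethoxy)phenyl]chroman
Conditions: Pd(OAc)2 (5 mol %), 2-(di-tert-butylphosphino)-1,1'-binaphthyl (6 mol %), Cs2CO3, toluene, 65 °C
Reagents that add atoms: none
Why: Palladium-catalysed intramolecular C–O coupling (Buchwald–Hartwig etherification): oxidative addition of the aryl bromide to zerovalent palladium, alkoxide binding and reductive elimination close the six-membered ring of chroman 2; the bulky biaryl phosphine favours reductive elimination over β-hydride elimination, and no bond at C3'' is broken.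

Step 16
Reactants: 23 (3R)-7-(benzyloxy)-3-[3,5-bis(methoxymethoxy)phenyl]chroman
Product: 24 5-[(3R)-7-(benzyloxy)chroman-3-yl]benzene-1,3-diol
Conditions: HCl (conc., cat.), MeOH, 45 °C
Reagents that add atoms: none
Why: Acid-catalysed cleavage of the two aryl methoxymethyl acetals by acetal exchange with methanol; benzyl ether, chroman ring and the C3'' centre are inert to dilute methanolic HCl.

Step 17
Reactants: 24 5-[(3R)-7-(benzyloxy)chroman-3-yl]benzene-1,3-diol
Product: 26 2-[(3R)-7-(benzyloxy)chroman-3-yl]-4,6-dihydroxybenzaldehyde, via iminium chloride 25 (not isolated)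
Conditions: POCl3, DMF, MeCN, 0 °C; then H2O, 50 °C
Reagents that add atoms: N,N-dimethylformamide, CN(C)C=O; water, O
Why: Vilsmeier–Haack formylation through iminium salt 25; the free resorcinol ring D is far more nucleophilic than the dialkoxy ring F, and attack is expected para to one hydroxyl and ortho to the other, next to the alkyl substituent, as is usual for 5-alkylresorcinols, the position between the hydroxyls being the minor site.

Step 18
Reactants: 26 2-[(3R)-7-(benzyloxy)chroman-3-yl]-4,6-dihydroxybenzaldehyde
Product: 27 4-(benzyloxy)-2-[(3R)-7-(benzyloxy)chroman-3-yl]-6-hydroxybenzaldehyde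
Conditions: BnBr (1.05 equiv), NaHCO3, KI (cat.), MeCN, 70 °C
Reagents that add atoms: benzyl bromide, BrCc1ccccc1
Why: Regioselective Williamson etherification of a 2,4-dihydroxybenzaldehyde-type system: the 6-hydroxyl (D2) is held in a hydrogen bond to the formyl oxygen and is not ionised by NaHCO3, so only the 4-hydroxyl (D4) should be benzylated.

Step 19
Reactants: 27 4-(benzyloxy)-2-[(3R)-7-(benzyloxy)chroman-3-yl]-6-hydroxybenzaldehyde
Product: 28 4-(benzyloxy)-2-[(3R)-7-(benzyloxy)chroman-3-yl]-6-methoxybenzaldehyde
Conditions: MeI, K2CO3, DMF, rt → 40 °C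
Reagents that add atoms: iodomethane, CI
Why: Williamson methylation; the chelated D2 hydroxyl is ionised by K2CO3 in DMF and alkylated by the small electrophile, and no other acidic site is present.

Step 20
Reactants: 9 5-(benzyloxy)-2-bromophenol; 28 4-(benzyloxy)-2-[(3R)-7-(benzyloxy)chroman-3-yl]-6-methoxybenzaldehyde
Product: 30 [4-(benzyloxy)-2-hydroxyphenyl]{4-(benzyloxy)-2-[(3R)-7-(benzyloxy)chroman-3-yl]-6-methoxyphenyl}methanol (both carbinol epimers), via dilithio phenoxide 29 (not isolated)
Conditions: 9 (3 equiv), n-BuLi (2 equiv per 9), THF, −78 → 0 °C; then 28, −78 °C → rt; aq. NH4Cl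
Reagents that add atoms: none
Why: Deprotonation of the phenol and bromine–lithium exchange give the ortho-lithiated lithium phenoxide 29, which adds to the aldehyde (1,2-addition of an aryllithium) without any protecting group on the ring A hydroxyl; the carbinol centre forms without control, which does not matter because it is lost in step 21.

Step 21
Reactants: 30 [4-(benzyloxy)-2-hydroxyphenyl]{4-(benzyloxy)-2-[(3R)-7-(benzyloxy)chroman-3-yl]-6-methoxyphenyl}methanol; 5 2-(benzyloxy)-4-[(E)-2-ethoxyethenyl]-1,3-dimethoxybenzene
Product: 32 (2S,3R,4S)-7-(benzyloxy)-4-{4-(benzyloxy)-2-[(3R)-7-(benzyloxy)chroman-3-yl]-6-methoxyphenyl}-3-[3-(benzyloxy)-2,4-dimethoxyphenyl]-2-ethoxychroman, via ortho-quinone methide 31 (not isolated)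
Conditions: TRIP (10 mol %, antipode that gives the (3R,4S)-chroman), 5 (2 equiv), 5 Å MS, toluene, 0 °C → rt
Reagents that add atoms: none
Why: The phosphoric acid protonates the carbinol of 30 and water leaves with help from the para 7-benzyloxy group and from donor ring D, so both carbinol epimers funnel into the same (E)-configured ortho-quinone methide 31, which stays hydrogen-bonded to the catalyst through its carbonyl oxygen. The electron-rich β-carbon of 5 then attacks the methide carbon (C3–C4) while the methide oxygen closes on the incipient oxocarbenium carbon (O1–C2), an asynchronous inverse-electron-demand oxa-[4+2] cycloaddition; the closest known reaction type is the chiral phosphoric acid-catalysed [4+2] cycloaddition of in situ ortho-quinone methides with enol ethers and enamides. The pyran ring of chroman 1 closes as a six-membered ring in this hetero-Diels–Alder mode, driven by re-aromatisation of ring A. C4 is set by the catalyst, whose 3,3'-aryl groups leave one face of the bound planar methide open; ring D is twisted out of the methide plane and the C3'' centre is too remote to bias the faces, so this is catalyst control with a matched and a mismatched acid enantiomer. C3 follows from C4 through the endo-ethoxy, exo-aryl approach to the (E)-methide, which places ring E trans to ring D. C2 is fixed trans to C3 by the (E) geometry of 5 (suprafacial addition) and cis to C4 by the endo approach, and it is removed in step 22. The step needs regioselectivity, secured by the matched polarity of methide carbon and enol ether β-carbon, and chemoselectivity against hydrolysis of 5 and oligomerisation of 31, secured by molecular sieves, an excess of 5 and the two ortho substituents of ring D, which shield the methide from bulkier partners.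

Step 22
Reactants: 32 (2S,3R,4S)-7-(benzyloxy)-4-{4-(benzyloxy)-2-[(3R)-7-(benzyloxy)chroman-3-yl]-6-methoxyphenyl}-3-[3-(benzyloxy)-2,4-dimethoxyphenyl]-2-ethoxychroman
Product: 34 (3R,4S)-7-(benzyloxy)-4-{4-(benzyloxy)-2-[(3R)-7-(benzyloxy)chroman-3-yl]-6-methoxyphenyl}-3-[3-(benzyloxy)-2,4-dimethoxyphenyl]chroman, via cyclic oxocarbenium ion 33 (not isolated)
Conditions: Et3SiH, BF3·OEt2, CH2Cl2, −78 → −40 °C
Reagents that add atoms: none
Why: Ionic hydrogenation of a cyclic O,O-acetal: BF3 ionises the C2–OEt bond to oxocarbenium ion 33, which the excess silane reduces at C2; C3 and C4 are not part of any bond that breaks, and the low temperature should let hydride transfer outrun proton loss from C3 and spare the benzyl ethers.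

Step 23
Reactants: 34 (3R,4S)-7-(benzyloxy)-4-{4-(benzyloxy)-2-[(3R)-7-(benzyloxy)chroman-3-yl]-6-methoxyphenyl}-3-[3-(benzyloxy)-2,4-dimethoxyphenyl]chroman
Product: 35 (3R,4S)-4-{4-hydroxy-2-[(3R)-7-hydroxychroman-3-yl]-6-methoxyphenyl}-3-(3-hydroxy-2,4-dimethoxyphenyl)chroman-7-ol
Conditions: H2 (1 atm), Pd/C (10 %), EtOAc/MeOH, rt
Reagents that add atoms: none
Why: Hydrogenolysis of the four benzyl aryl ethers under neutral conditions; methyl ethers, both chroman rings and all three stereocentres are untouched.

## Compound list

1 | 2,6-dimethoxyphenol | COc1cccc(OC)c1O | starting material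
2 | 2-(benzyloxy)-1,3-dimethoxybenzene | COc1cccc(OC)c1OCc1ccccc1 | intermediate
3 | 2-(benzyloxy)-4-bromo-1,3-dimethoxybenzene | COc1ccc(Br)c(OC)c1OCc1ccccc1 | intermediate
4 | (E)-2-(2-ethoxyethenyl)-4,4,5,5-tetramethyl-1,3,2-dioxaborolane | CCO/C=C/B1OC(C)(C)C(C)(C)O1 | starting material
5 | 2-(benzyloxy)-4-[(E)-2-ethoxyethenyl]-1,3-dimethoxybenzene (ring E enol ether) | CCO/C=C/c1ccc(OC)c(OCc2ccccc2)c1OC | intermediate
6 | 3-(benzyloxy)phenol | Oc1cccc(OCc2ccccc2)c1 | starting material
7 | 3-(benzyloxy)phenyl acetate | CC(=O)Oc1cccc(OCc2ccccc2)c1 | intermediate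
8 | 5-(benzyloxy)-2-bromophenyl acetate | CC(=O)Oc1cc(OCc2ccccc2)ccc1Br | intermediate
9 | 5-(benzyloxy)-2-bromophenol | Oc1cc(OCc2ccccc2)ccc1Br | intermediate
10 | 2-bromo-4-hydroxybenzaldehyde | O=Cc1ccc(O)cc1Br | starting material
11 | 4-(benzyloxy)-2-bromobenzaldehyde | O=Cc1ccc(OCc2ccccc2)cc1Br | intermediate
12 | [4-(benzyloxy)-2-bromophenyl]methanol | OCc1ccc(OCc2ccccc2)cc1Br | intermediate
13 | 4-(benzyloxy)-2-bromo-1-(bromomethyl)benzene | BrCc1ccc(OCc2ccccc2)cc1Br | intermediate
14 | methyl (3,5-dihydroxyphenyl)acetate | COC(=O)Cc1cc(O)cc(O)c1 | starting material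
15 | methyl [3,5-bis(methoxymethoxy)phenyl]acetate | COC(=O)Cc1cc(OCOC)cc(OCOC)c1 | intermediate
16 | [3,5-bis(methoxymethoxy)phenyl]acetic acid | OC(=O)Cc1cc(OCOC)cc(OCOC)c1 | intermediate
17 | (R)-4-benzyloxazolidin-2-one | O=C1N[C@H](Cc2ccccc2)CO1 | starting material
18 | mixed pivalic anhydride of 16 (formed in the flask) | CC(C)(C)C(=O)OC(=O)Cc1cc(OCOC)cc(OCOC)c1 | intermediate
19 | (4R)-4-benzyl-3-{[3,5-bis(methoxymethoxy)phenyl]acetyl}-1,3-oxazolidin-2-one | COCOc1cc(CC(=O)N2[C@H](Cc3ccccc3)COC2=O)cc(OCOC)c1 | intermediate
20 | sodium (Z)-enolate of 19 (formed in the flask) | [Na+].[O-]/C(=C\c1cc(OCOC)cc(OCOC)c1)N1[C@H](Cc2ccccc2)COC1=O | intermediate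
21 | (4R)-4-benzyl-3-{(2R)-3-[4-(benzyloxy)-2-bromophenyl]-2-[3,5-bis(methoxymethoxy)phenyl]propanoyl}-1,3-oxazolidin-2-one | COCOc1cc(OCOC)cc(c1)[C@@H](Cc1ccc(OCc2ccccc2)cc1Br)C(=O)N1[C@H](Cc2ccccc2)COC1=O | intermediate
22 | (2R)-3-[4-(benzyloxy)-2-bromophenyl]-2-[3,5-bis(methoxymethoxy)phenyl]propan-1-ol | COCOc1cc(OCOC)cc(c1)[C@@H](Cc1ccc(OCc2ccccc2)cc1Br)CO | intermediate
23 | (3R)-7-(benzyloxy)-3-[3,5-bis(methoxymethoxy)phenyl]chroman | COCOc1cc(OCOC)cc(c1)[C@@H]1COc2cc(OCc3ccccc3)ccc2C1 | intermediate
24 | 5-[(3R)-7-(benzyloxy)chroman-3-yl]benzene-1,3-diol | Oc1cc(O)cc(c1)[C@@H]1COc2cc(OCc3ccccc3)ccc2C1 | intermediate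
25 | N-({2-[(3R)-7-(benzyloxy)chroman-3-yl]-4,6-dihydroxyphenyl}methylidene)-N-methylmethanaminium chloride (formed in the flask) | C[N+](C)=Cc1c(O)cc(O)cc1[C@@H]1COc2cc(OCc3ccccc3)ccc2C1.[Cl-] | intermediate
26 | 2-[(3R)-7-(benzyloxy)chroman-3-yl]-4,6-dihydroxybenzaldehyde | O=Cc1c(O)cc(O)cc1[C@@H]1COc2cc(OCc3ccccc3)ccc2C1 | intermediate
27 | 4-(benzyloxy)-2-[(3R)-7-(benzyloxy)chroman-3-yl]-6-hydroxybenzaldehyde | O=Cc1c(O)cc(OCc2ccccc2)cc1[C@@H]1COc2cc(OCc3ccccc3)ccc2C1 | intermediate
28 | 4-(benzyloxy)-2-[(3R)-7-(benzyloxy)chroman-3-yl]-6-methoxybenzaldehyde | O=Cc1c(OC)cc(OCc2ccccc2)cc1[C@@H]1COc2cc(OCc3ccccc3)ccc2C1 | intermediate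
29 | lithium 5-(benzyloxy)-2-lithiophenoxide (formed in the flask) | [Li]Oc1cc(OCc2ccccc2)ccc1[Li] | intermediate
30 | [4-(benzyloxy)-2-hydroxyphenyl]{4-(benzyloxy)-2-[(3R)-7-(benzyloxy)chroman-3-yl]-6-methoxyphenyl}methanol (both carbinol epimers) | OC(c1ccc(OCc2ccccc2)cc1O)c1c(OC)cc(OCc2ccccc2)cc1[C@@H]1COc2cc(OCc3ccccc3)ccc2C1 | intermediate
31 | (6E)-3-(benzyloxy)-6-({4-(benzyloxy)-2-[(3R)-7-(benzyloxy)chroman-3-yl]-6-methoxyphenyl}methylidene)cyclohexa-2,4-dien-1-one (ortho-quinone methide, formed in the flask) | O=C1C=C(OCc2ccccc2)C=C/C1=C\c1c(OC)cc(OCc2ccccc2)cc1[C@@H]1COc2cc(OCc3ccccc3)ccc2C1 | intermediate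
32 | (2S,3R,4S)-7-(benzyloxy)-4-{4-(benzyloxy)-2-[(3R)-7-(benzyloxy)chroman-3-yl]-6-methoxyphenyl}-3-[3-(benzyloxy)-2,4-dimethoxyphenyl]-2-ethoxychroman | COc1ccc([C@@H]2[C@@H](OCC)Oc3cc(OCc4ccccc4)ccc3[C@H]2c2c(OC)cc(OCc3ccccc3)cc2[C@@H]2COc3cc(OCc4ccccc4)ccc3C2)c(OC)c1OCc1ccccc1 | intermediate
33 | cyclic oxocarbenium ion from 32 (O1=C2 cation, 3R,4S; formed in the flask) | COc1ccc([C@@H]2C=[O+]c3cc(OCc4ccccc4)ccc3[C@H]2c2c(OC)cc(OCc3ccccc3)cc2[C@@H]2COc3cc(OCc4ccccc4)ccc3C2)c(OC)c1OCc1ccccc1 | intermediate
34 | (3R,4S)-7-(benzyloxy)-4-{4-(benzyloxy)-2-[(3R)-7-(benzyloxy)chroman-3-yl]-6-methoxyphenyl}-3-[3-(benzyloxy)-2,4-dimethoxyphenyl]chroman | COc1ccc([C@@H]2COc3cc(OCc4ccccc4)ccc3[C@H]2c2c(OC)cc(OCc3ccccc3)cc2[C@@H]2COc3cc(OCc4ccccc4)ccc3C2)c(OC)c1OCc1ccccc1 | intermediate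
35 | (3R,4S)-4-{4-hydroxy-2-[(3R)-7-hydroxychroman-3-yl]-6-methoxyphenyl}-3-(3-hydroxy-2,4-dimethoxyphenyl)chroman-7-ol | COc1ccc([C@@H]2COc3cc(O)ccc3[C@H]2c2c(OC)cc(O)cc2[C@@H]2COc3cc(O)ccc3C2)c(OC)c1O | target

## Step count and risks

Total: 23 steps. Longest linear sequence: 14 steps (steps 10 to 23, starting from 14).

Least certain steps:

**Step 21 (key step).**
- What may go wrong: slow cycloaddition, because the methide carbon carries a 2,6-disubstituted aryl group and the enol ether a β-aryl group; poor facial selectivity, because the enol ether has no N–H to bind the catalyst and the acid may be mismatched with C3''; loss of endo selectivity, which would give the 3,4-cis series; hydrolysis of the enol ether by the water set free; oligomerisation of the methide.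
- Fallback (sets out from 30 and 5, returns at 34): 5 is hydrolysed with dilute aqueous acid in THF to 2-[3-(benzyloxy)-2,4-dimethoxyphenyl]acetaldehyde F1. 30 and F1 are then combined with α,α-diphenylprolinol trimethylsilyl ether (the enantiomer that gives 3R) and benzoic acid. The enamine of F1 adds to the methide 31 and the phenol closes on the released aldehyde to give the trans-3,4-disubstituted (3R,4S)-chroman-2-ol F2 (enamine-catalysed formal [4+2] reaction of ortho-quinone methides with aldehydes, a known reaction type). Et3SiH and BF3·OEt2 then reduce F2 to 34.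
- What changes: activation moves from the methide alone to covalent activation of the 2π partner, whose stereocontrol does not depend on hydrogen bonding to an enol ether.

**Step 17.**
- What may go wrong: formylation between the two hydroxyls instead of next to the secondary alkyl substituent, because that substituent hinders D1; double formylation; some attack on ring F.
- Fallback (sets out from 24, returns at 27): 24 is monobenzylated with one equivalent of BnBr and K2CO3 in DMF (statistical, unreacted 24 recovered) to 3-(benzyloxy)-5-[(3R)-7-(benzyloxy)chroman-3-yl]phenol F3. F3 is formylated with MgCl2, Et3N and paraformaldehyde in MeCN at reflux (Casnati–Skattebøl ortho-formylation). The magnesium phenoxide delivers the electrophile only ortho to the free hydroxyl, and of the two ortho sites the one para to the benzyloxy group (D1) is preferred over the one wedged between the two oxygens. This gives 27 directly.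
- What changes: the oxygens are differentiated before the formylation, and a phenoxide-directed reaction replaces a freely orienting electrophilic substitution.

**Step 20.**
- What may go wrong: incomplete addition, because the dilithio phenoxide is aggregated, poorly soluble and a weak nucleophile toward a hindered, electron-rich aldehyde; ionisation of the doubly activated benzhydrol during work-up or chromatography.
- Fallback (sets out from 9, returns at 30): 9 is allylated (allyl bromide, K2CO3, DMF) to 2-(allyloxy)-4-(benzyloxy)-1-bromobenzene F4. Bromine–lithium exchange with n-BuLi at −78 °C gives the soluble monolithium reagent [2-(allyloxy)-4-(benzyloxy)phenyl]lithium F5, which is added to 28 to give the O-allyl benzhydrol F6. F6 has no free ortho hydroxyl and can be purified without forming a methide. Pd(PPh3)4 and morpholine in THF at rt remove the allyl group under neutral conditions and give 30 just before step 21.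

**Step 22.**
- What may go wrong: proton loss from C3 of the cation (formation of the 4H-chromene and loss of the C3 configuration) competing with hydride transfer; cleavage of benzyl ethers by the Lewis acid.
- Fallback (sets out from 32, returns at 34): 32 is hydrolysed with pyridinium p-toluenesulfonate in aqueous acetone to the chroman-2-ol F2 already described under step 21. NaBH4 reduces its open hydroxy-aldehyde form to (2R,3S)-2-[3-(benzyloxy)-2,4-dimethoxyphenyl]-3-[4-(benzyloxy)-2-hydroxyphenyl]-3-{4-(benzyloxy)-2-[(3R)-7-(benzyloxy)chroman-3-yl]-6-methoxyphenyl}propan-1-ol F7. A Mitsunobu reaction (PPh3, DIAD, THF) closes O1–C2 by SN2 displacement at the primary carbon and gives 34.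
- What changes: C2 is reduced at the aldehyde oxidation level under basic conditions, so no cation next to C3 is present during the reduction.

## Further compounds

F1 | step 21 | 2-[3-(benzyloxy)-2,4-dimethoxyphenyl]acetaldehyde | O=CCc1ccc(OC)c(OCc2ccccc2)c1OC
F2 | step 21 | (3R,4S)-7-(benzyloxy)-4-{4-(benzyloxy)-2-[(3R)-7-(benzyloxy)chroman-3-yl]-6-methoxyphenyl}-3-[3-(benzyloxy)-2,4-dimethoxyphenyl]chroman-2-ol (both C2 epimers) | COc1ccc([C@@H]2C(O)Oc3cc(OCc4ccccc4)ccc3[C@H]2c2c(OC)cc(OCc3ccccc3)cc2[C@@H]2COc3cc(OCc4ccccc4)ccc3C2)c(OC)c1OCc1ccccc1
F3 | step 17 | 3-(benzyloxy)-5-[(3R)-7-(benzyloxy)chroman-3-yl]phenol | Oc1cc(OCc2ccccc2)cc(c1)[C@@H]1COc2cc(OCc3ccccc3)ccc2C1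
F4 | step 20 | 2-(allyloxy)-4-(benzyloxy)-1-bromobenzene | C=CCOc1cc(OCc2ccccc2)ccc1Br
F5 | step 20 | [2-(allyloxy)-4-(benzyloxy)phenyl]lithium | [Li]c1ccc(OCc2ccccc2)cc1OCC=C
F6 | step 20 | [2-(allyloxy)-4-(benzyloxy)phenyl]{4-(benzyloxy)-2-[(3R)-7-(benzyloxy)chroman-3-yl]-6-methoxyphenyl}methanol (both carbinol epimers) | C=CCOc1cc(OCc2ccccc2)ccc1C(O)c1c(OC)cc(OCc2ccccc2)cc1[C@@H]1COc2cc(OCc3ccccc3)ccc2C1
F7 | step 22 | (2R,3S)-2-[3-(benzyloxy)-2,4-dimethoxyphenyl]-3-[4-(benzyloxy)-2-hydroxyphenyl]-3-{4-(benzyloxy)-2-[(3R)-7-(benzyloxy)chroman-3-yl]-6-methoxyphenyl}propan-1-ol | COc1ccc([C@H](CO)[C@@H](c2ccc(OCc3ccccc3)cc2O)c2c(OC)cc(OCc3ccccc3)cc2[C@@H]2COc3cc(OCc4ccccc4)ccc3C2)c(OC)c1OCc1ccccc1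
A1 | alternative 1 | 5-(benzyloxy)-3-methoxy-2-(trimethylsilyl)phenyl trifluoromethanesulfonate | COc1cc(OCc2ccccc2)cc(OS(=O)(=O)C(F)(F)F)c1[Si](C)(C)C
A2 | alternative 1 | methyl 2-[4-(benzyloxy)-2-(methoxymethoxy)benzyl]-3-[4-(benzyloxy)-2-(methoxymethoxy)phenyl]-3-oxopropanoate (racemic) | COC(=O)C(Cc1ccc(OCc2ccccc2)cc1OCOC)C(=O)c1ccc(OCc2ccccc2)cc1OCOC
A3 | alternative 1 | methyl 2-{5-(benzyloxy)-2-[4-(benzyloxy)-2-(methoxymethoxy)benzoyl]-3-methoxyphenyl}-3-[4-(benzyloxy)-2-(methoxymethoxy)phenyl]propanoate (racemic) | COC(=O)C(Cc1ccc(OCc2ccccc2)cc1OCOC)c1cc(OCc2ccccc2)cc(OC)c1C(=O)c1ccc(OCc2ccccc2)cc1OCOC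
A4 | alternative 2 | (3R,4S)-7-(benzyloxy)-4-[4-(benzyloxy)-2-bromo-6-methoxyphenyl]-3-[3-(benzyloxy)-2,4-dimethoxyphenyl]chroman | COc1ccc([C@@H]2COc3cc(OCc4ccccc4)ccc3[C@H]2c2c(OC)cc(OCc3ccccc3)cc2Br)c(OC)c1OCc1ccccc1
A5 | alternative 2 | 2-ethenyl-4,4,5,5-tetramethyl-1,3,2-dioxaborolane | C=CB1OC(C)(C)C(C)(C)O1
A6 | alternative 2 | 4-(benzyloxy)-2-(methoxymethoxy)phenyl trifluoromethanesulfonate | COCOc1cc(OCc2ccccc2)ccc1OS(=O)(=O)C(F)(F)F
A7 | alternative 2 | (3R,4S)-7-(benzyloxy)-4-{4-(benzyloxy)-2-[2-[4-(benzyloxy)-2-(methoxymethoxy)phenyl]-1-(4,4,5,5-tetramethyl-1,3,2-dioxaborolan-2-yl)ethyl]-6-methoxyphenyl}-3-[3-(benzyloxy)-2,4-dimethoxyphenyl]chroman (one configuration at the boron-bearing carbon) | COc1ccc([C@@H]2COc3cc(OCc4ccccc4)ccc3[C@H]2c2c(OC)cc(OCc3ccccc3)cc2[C@@H](Cc2ccc(OCc3ccccc3)cc2OCOC)B2OC(C)(C)C(C)(C)O2)c(OC)c1OCc1ccccc1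
A8 | alternative 3 | 4-{(3R,4S)-7-(benzyloxy)-3-[3-(benzyloxy)-2,4-dimethoxyphenyl]chroman-4-yl}-3-[(3R)-7-(benzyloxy)chroman-3-yl]-1-diazobut-3-en-2-one | COc1ccc([C@@H]2COc3cc(OCc4ccccc4)ccc3[C@H]2C=C(C(=O)C=[N+]=[N-])[C@@H]2COc3cc(OCc4ccccc4)ccc3C2)c(OC)c1OCc1ccccc1
A9 | alternative 3 | (ethynyloxy)tri(propan-2-yl)silane | C#CO[Si](C(C)C)(C(C)C)C(C)C
A10 | alternative 3 | 2-{(3R,4S)-7-(benzyloxy)-3-[3-(benzyloxy)-2,4-dimethoxyphenyl]chroman-4-yl}-3-[(3R)-7-(benzyloxy)chroman-3-yl]-5-{[tri(propan-2-yl)silyl]oxy}phenol | COc1ccc([C@@H]2COc3cc(OCc4ccccc4)ccc3[C@H]2c2c(O)cc(O[Si](C(C)C)(C(C)C)C(C)C)cc2[C@@H]2COc3cc(OCc4ccccc4)ccc3C2)c(OC)c1OCc1ccccc1
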